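With C1 as the carboxyl carbon, the 1,2-dioxolane ring comprises C3, C4, C5 and the two peroxide oxygens. Each oxygenated ring carbon (C3, C5) is quaternary and carries one methyl group, and a lone CH2 (C4) lies between them. The route cuts this pattern at C4–C5 and O–C3. A methyl-ketone peroxycarbenium ion brings C5 plus the O–O unit and a 2-methyl-1-alkene brings C4 and C3, so one Lewis-acid operation makes the ring, two bonds and both ring stereocentres. The precursor is the methoxy triethylsilylperoxy ketal of the (4R)-methyl ketone already bearing the full E,E-styryl diene chain. Its partner is silyl-protected 3-methylbut-3-en-1-ol. C7 is set catalytically beforehand; ring isomers are separated.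

Key step: step 14

Assumption: the (R,Sp)-configured Josiphos ligand is taken to deliver methyl to the Re face of the enone β-carbon, as with related linear E-acceptors; if a first run shows the opposite sense, the equally available mirror-image ligand is used.

Remark: locants C1–C17 are those of the target chain. The spatial arrangement at C3 is the same in all ring compounds. Its CIP label is R in the silyl ether and the alcohol and S in the aldehyde and the acid, because the rank of the C2 arm changes. The ring methyl groups are trans.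

Step 1
Reactants: 1 cinnamyl chloride; 2 tert-butyl acetate
Product: 4 tert-butyl (4E)-5-phenylpent-4-enoate, via lithium enolate 3 (not isolated)
Conditions: LDA (1.1 equiv), THF, −78 °C; then 1, DMPU, −78 °C → rt
Reagents that add atoms: none
Why: SN2 alkylation of a stable lithium ester enolate at the primary allylic carbon adds the two carbons (C13, C14) that the cinnamyl unit lacks for the five-carbon C13–C17 segment, and it leaves the E-styryl bond untouched.

Step 2
Reactants: 4 tert-butyl (4E)-5-phenylpent-4-enoate
Product: 5 (4E)-5-phenylpent-4-en-1-ol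
Conditions: LiAlH4, Et2O, 0 °C → rt; aqueous NaOH work-up
Reagents that add atoms: none
Why: Hydride reduction of an ester to the primary alcohol, to which the isolated styryl alkene is inert.

Step 3
Reactants: 5 (4E)-5-phenylpent-4-en-1-ol
Product: 6 1-phenyl-5-{[(4E)-5-phenylpent-4-en-1-yl]sulfanyl}-1H-tetrazole
Conditions: 1-phenyl-1H-tetrazole-5-thiol, PPh3, DIAD, THF, 0 °C → rt
Reagents that add atoms: 1-phenyl-1H-tetrazole-5-thiol, Sc1nnnn1-c1ccccc1
Why: Mitsunobu thioetherification of an unhindered primary alcohol by an acidic heteroaryl thiol proceeds by SN2 displacement of the oxyphosphonium group.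

Step 4
Reactants: 6 1-phenyl-5-{[(4E)-5-phenylpent-4-en-1-yl]sulfanyl}-1H-tetrazole
Product: 7 1-phenyl-5-{[(4E)-5-phenylpent-4-en-1-yl]sulfonyl}-1H-tetrazole
Conditions: 30% aq H2O2, (NH4)6Mo7O24·4H2O (10 mol %), EtOH, 0 °C → rt
Reagents that add atoms: hydrogen peroxide, OO
Why: Molybdate-catalysed sulfide-to-sulfone oxidation is much faster than epoxidation of a styryl alkene, so only sulfur should be oxidised.

Step 5
Reactants: 8 cyclohexene
Product: 11 6,6-dimethoxyhexanal, via hydroperoxy aldehyde 9 (not isolated), via hydroperoxy acetal 10 (not isolated)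
Conditions: O3, CH2Cl2–MeOH, −78 °C; TsOH·H2O (cat.), rt; NaHCO3; Me2S, rt
Reagents that add atoms: ozone, [O-][O+]=O; methanol, CO
Why: Ozonolysis in methanol (Criegee mechanism) gives two different termini, so acetalisation of the free aldehyde followed by sulfide reduction of the methoxy hydroperoxide end delivers the monoprotected dialdehyde in one flask.

Step 6
Reactants: 7 1-phenyl-5-{[(4E)-5-phenylpent-4-en-1-yl]sulfonyl}-1H-tetrazole; 11 6,6-dimethoxyhexanal
Product: 13 [(1E,5E)-11,11-dimethoxyundeca-1,5-dien-1-yl]benzene, via potassiated sulfone 12 (not isolated)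
Conditions: KHMDS, DME, −60 °C; then 11, −60 °C → rt; aq NH4Cl
Reagents that add atoms: none
Why: Julia–Kocienski olefination, in which potassium in a coordinating solvent favours the open transition state whose adduct collapses (Smiles rearrangement, anti elimination) to the E-configured C12=C13 bond, any minor Z isomer being removable on AgNO3-impregnated silica.

Step 7
Reactants: 13 [(1E,5E)-11,11-dimethoxyundeca-1,5-dien-1-yl]benzene
Product: 14 (6E,10E)-11-phenylundeca-6,10-dienal
Conditions: TsOH·H2O (cat.), acetone–H2O, rt
Reagents that add atoms: water, O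
Why: Acid-catalysed acetal hydrolysis, with no other acid-labile group in the molecule.

Step 8
Reactants: 14 (6E,10E)-11-phenylundeca-6,10-dienal; 15 1-(triphenylphosphoranylidene)propan-2-one
Product: 16 (3E,9E,13E)-14-phenyltetradeca-3,9,13-trien-2-one
Conditions: CH2Cl2, reflux
Reagents that add atoms: none
Why: Wittig reaction of a stabilised ylide, which should give the E-enone and leaves the remote alkenes alone.

Step 9
Reactants: 16 (3E,9E,13E)-14-phenyltetradeca-3,9,13-trien-2-one
Product: 18 (4R,9E,13E)-4-methyl-14-phenyltetradeca-9,13-dien-2-one, via magnesium enolate 17 (not isolated)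
Conditions: MeMgBr (1.2 equiv), CuBr·SMe2 (5 mol %), (R)-1-[(Sp)-2-(diphenylphosphino)ferrocenyl]ethyldicyclohexylphosphine (6 mol %), tBuOMe, −75 °C; aq NH4Cl
Reagents that add atoms: methylmagnesium bromide, C[Mg]Br
Why: Copper-catalysed asymmetric conjugate addition of a Grignard reagent, in which the chiral diphosphine–copper complex binds the s-cis enone and transfers methyl to the Re face of C4, setting the future C7 as R, while the low temperature lets catalysed 1,4-addition outrun direct 1,2-addition.

Step 10
Reactants: 18 (4R,9E,13E)-4-methyl-14-phenyltetradeca-9,13-dien-2-one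
Product: 19 (4R,9E,13E)-2,2-dimethoxy-4-methyl-14-phenyltetradeca-9,13-diene
Conditions: HC(OMe)3, MeOH, TsOH·H2O (cat.), rt; Et3N quench
Reagents that add atoms: trimethyl orthoformate, COC(OC)OC; methanol, CO
Why: Acid-catalysed ketalisation driven by the orthoester as water scavenger, and the stereocentre is β to the carbonyl group so it cannot epimerise.

Step 11
Reactants: 19 (4R,9E,13E)-2,2-dimethoxy-4-methyl-14-phenyltetradeca-9,13-diene
Product: 20 (4R,9E,13E)-2-hydroperoxy-2-methoxy-4-methyl-14-phenyltetradeca-9,13-diene (both C2 epimers)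
Conditions: anhydrous H2O2 in Et2O (2 equiv), PPTS (10 mol %), Et2O–MeOH, 0 °C; NaHCO3
Reagents that add atoms: hydrogen peroxide, OO
Why: Acid-catalysed trans-ketalisation (perhydrolysis), in which the oxocarbenium ion from 19 is captured by the more nucleophilic H2O2, limited peroxide and methanol co-solvent hold the equilibrium at single exchange, and the alkenes are inert to H2O2 without a metal or peracid.

Step 12
Reactants: 20 (4R,9E,13E)-2-hydroperoxy-2-methoxy-4-methyl-14-phenyltetradeca-9,13-diene (both C2 epimers)
Product: 21 (4R,9E,13E)-2-methoxy-4-methyl-14-phenyl-2-(triethylsilylperoxy)tetradeca-9,13-diene (both C2 epimers)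
Conditions: Et3SiCl, imidazole, DMF, 0 °C; chromatography on Et3N-deactivated silica
Reagents that add atoms: chlorotriethylsilane, CC[Si](Cl)(CC)CC
Why: O-silylation of a hydroperoxide under mild base removes the acidic OOH proton and installs the group that later leaves from oxygen when the ring closes.

Step 13
Reactants: 22 3-methylbut-3-en-1-ol
Product: 23 tert-butyl[(3-methylbut-3-en-1-yl)oxy]diphenylsilane
Conditions: TBDPSCl, imidazole, CH2Cl2, rt
Reagents that add atoms: tert-butyl(chloro)diphenylsilane, CC(C)(C)[Si](Cl)(c1ccccc1)c1ccccc1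
Why: Standard silyl ether formation, chosen because the bulky, weakly basic silyl ether oxygen survives SnCl4 at low temperature and cannot trap the later C3 cation (a four-membered ring would be needed), whereas an acyl group could do so through a six-membered dioxanylium ion.

Step 14
Reactants: 21 (4R,9E,13E)-2-methoxy-4-methyl-14-phenyl-2-(triethylsilylperoxy)tetradeca-9,13-diene (both C2 epimers); 23 tert-butyl[(3-methylbut-3-en-1-yl)oxy]diphenylsilane
Product: 26 tert-butyl(2-{(3R,5R)-3,5-dimethyl-5-[(2R,7E,11E)-2-methyl-12-phenyldodeca-7,11-dien-1-yl]-1,2-dioxolan-3-yl}ethoxy)diphenylsilane, via peroxycarbenium ion 24 (not isolated), via tertiary C3 cation 25 (not isolated)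
Conditions: 23 (5 equiv), SnCl4 (1.1 equiv), 2,6-di-tert-butyl-4-methylpyridine (0.3 equiv), CH2Cl2 (high dilution), −78 °C, slow addition of 21; aq NaHCO3; silica gel, then preparative HPLC
Reagents that add atoms: none
Why: SnCl4 abstracts methoxide from either C2 epimer of 21 to give the planar ion 24, the CH2 terminus of 23 attacks it in the Markovnikov sense (C4–C5 bond) leaving cation 25, and the outer, silyl-bearing peroxide oxygen traps that cation (O–C3 bond) with release of the Et3Si group. This is the known Lewis-acid-mediated (3+2) annulation of silylperoxy ketals with simple alkenes, applied here to a longer chain. The one new ring, the 1,2-dioxolane, closes by five-membered capture of a free carbocation by oxygen, which counts as 5-endo relative to the original C=C but escapes the usual geometric penalty because the π bond has already been consumed. C5 arises in the C–C bond formation essentially without control, since the two flanks of 24 (CH3 and CH2–C7) differ little and C7 sits beyond a freely rotating CH2, and C3 arises in the closure, where only a weak preference for placing the C6 chain and the silyloxyethyl arm on opposite ring faces can be counted on. The wanted isomer 26 is therefore secured by separation from its three diastereomers, which is possible because the enantioenriched C7 centre turns every ring isomer into a diastereomer and the UV-active silyl group aids HPLC. Chemoselectivity over the chain alkenes, of which the styryl one could give a benzylic cation, rests on four factors: the excess of 23, the dilution of 21, the lower nucleophilicity of 1,2-disubstituted π bonds, and the medium-ring strain of any intramolecular attack; the hindered pyridine removes adventitious acid.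

Step 15
Reactants: 26 tert-butyl(2-{(3R,5R)-3,5-dimethyl-5-[(2R,7E,11E)-2-methyl-12-phenyldodeca-7,11-dien-1-yl]-1,2-dioxolan-3-yl}ethoxy)diphenylsilane
Product: 27 2-{(3R,5R)-3,5-dimethyl-5-[(2R,7E,11E)-2-methyl-12-phenyldodeca-7,11-dien-1-yl]-1,2-dioxolan-3-yl}ethan-1-ol
Conditions: Bu4NF, AcOH, THF, 0 °C → rt
Reagents that add atoms: none
Why: Fluoride-mediated silyl ether cleavage, safe for the peroxide because neither C3 nor C5 carries a hydrogen and base-induced Kornblum–DeLaMare fragmentation is therefore impossible.

Step 16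
Reactants: 27 2-{(3R,5R)-3,5-dimethyl-5-[(2R,7E,11E)-2-methyl-12-phenyldodeca-7,11-dien-1-yl]-1,2-dioxolan-3-yl}ethan-1-ol
Product: 29 2-{(3S,5R)-3,5-dimethyl-5-[(2R,7E,11E)-2-methyl-12-phenyldodeca-7,11-dien-1-yl]-1,2-dioxolan-3-yl}acetic acid, via dioxolanyl acetaldehyde 28 (not isolated)
Conditions: TEMPO (20 mol %), PhI(OAc)2 (2.5 equiv), CH2Cl2–H2O, rt
Reagents that add atoms: water, O
Why: Oxoammonium-catalysed oxidation of a primary alcohol through the aldehyde hydrate to the acid under weakly acidic conditions, which spare the alkenes and the O–O bond and avoid base-induced β-elimination of the peroxide from the aldehyde.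

Compound list
1 | cinnamyl chloride, (E)-(3-chloroprop-1-en-1-yl)benzene | ClC/C=C/c1ccccc1 | starting material
2 | tert-butyl acetate | CC(=O)OC(C)(C)C | starting material
3 | lithium enolate of tert-butyl acetate | [Li]OC(=C)OC(C)(C)C | intermediate
4 | tert-butyl (4E)-5-phenylpent-4-enoate | CC(C)(C)OC(=O)CC/C=C/c1ccccc1 | intermediate
5 | (4E)-5-phenylpent-4-en-1-ol | OCCC/C=C/c1ccccc1 | intermediate
6 | 1-phenyl-5-{[(4E)-5-phenylpent-4-en-1-yl]sulfanyl}-1H-tetrazole | S(CCC/C=C/c1ccccc1)c1nnnn1-c1ccccc1 | intermediate
7 | 1-phenyl-5-{[(4E)-5-phenylpent-4-en-1-yl]sulfonyl}-1H-tetrazole | O=S(=O)(CCC/C=C/c1ccccc1)c1nnnn1-c1ccccc1 | intermediate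
8 | cyclohexene | C1=CCCCC1 | starting material
9 | 6-hydroperoxy-6-methoxyhexanal (racemic) | COC(CCCCC=O)OO | intermediate
10 | 1-hydroperoxy-1,6,6-trimethoxyhexane (racemic) | COC(CCCCC(OC)OC)OO | intermediate
11 | 6,6-dimethoxyhexanal | COC(CCCCC=O)OC | intermediate
12 | α-potassiated sulfone derived from 7 | [K]C(CC/C=C/c1ccccc1)S(=O)(=O)c1nnnn1-c1ccccc1 | intermediate
13 | [(1E,5E)-11,11-dimethoxyundeca-1,5-dien-1-yl]benzene | COC(OC)CCCC/C=C/CC/C=C/c1ccccc1 | intermediate
14 | (6E,10E)-11-phenylundeca-6,10-dienal | O=CCCCC/C=C/CC/C=C/c1ccccc1 | intermediate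
15 | 1-(triphenylphosphoranylidene)propan-2-one | CC(=O)C=P(c1ccccc1)(c1ccccc1)c1ccccc1 | starting material
16 | (3E,9E,13E)-14-phenyltetradeca-3,9,13-trien-2-one | CC(=O)/C=C/CCCC/C=C/CC/C=C/c1ccccc1 | intermediate
17 | bromomagnesium (2Z,4R,9E,13E)-4-methyl-14-phenyltetradeca-2,9,13-trien-2-olate | C[C@H](CCCC/C=C/CC/C=C/c1ccccc1)/C=C(/C)O[Mg]Br | intermediate
18 | (4R,9E,13E)-4-methyl-14-phenyltetradeca-9,13-dien-2-one | C[C@H](CCCC/C=C/CC/C=C/c1ccccc1)CC(C)=O | intermediate
19 | (4R,9E,13E)-2,2-dimethoxy-4-methyl-14-phenyltetradeca-9,13-diene | C[C@H](CCCC/C=C/CC/C=C/c1ccccc1)CC(C)(OC)OC | intermediate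
20 | (4R,9E,13E)-2-hydroperoxy-2-methoxy-4-methyl-14-phenyltetradeca-9,13-diene, both C2 epimers | C[C@H](CCCC/C=C/CC/C=C/c1ccccc1)CC(C)(OC)OO | intermediate
21 | (4R,9E,13E)-2-methoxy-4-methyl-14-phenyl-2-(triethylsilylperoxy)tetradeca-9,13-diene, both C2 epimers | C[C@H](CCCC/C=C/CC/C=C/c1ccccc1)CC(C)(OC)OO[Si](CC)(CC)CC | intermediate
22 | 3-methylbut-3-en-1-ol | C=C(C)CCO | starting material
23 | tert-butyl[(3-methylbut-3-en-1-yl)oxy]diphenylsilane | C=C(C)CCO[Si](c1ccccc1)(c1ccccc1)C(C)(C)C | intermediate
24 | C5 peroxycarbenium ion, O-(triethylsilyloxy)oxocarbenium ion of ketone 18 | C[C@H](CCCC/C=C/CC/C=C/c1ccccc1)CC(C)=[O+]O[Si](CC)(CC)CC | intermediate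
25 | tertiary C3 carbocation after C4–C5 bond formation (the C5 epimer leading to 26 is drawn) | C[C@H](CCCC/C=C/CC/C=C/c1ccccc1)C[C@](C)(C[C+](C)CCO[Si](c1ccccc1)(c1ccccc1)C(C)(C)C)OO[Si](CC)(CC)CC | intermediate
26 | tert-butyl(2-{(3R,5R)-3,5-dimethyl-5-[(2R,7E,11E)-2-methyl-12-phenyldodeca-7,11-dien-1-yl]-1,2-dioxolan-3-yl}ethoxy)diphenylsilane, ring methyls trans | C[C@H](CCCC/C=C/CC/C=C/c1ccccc1)C[C@]1(C)C[C@@](C)(CCO[Si](c2ccccc2)(c2ccccc2)C(C)(C)C)OO1 | intermediate
27 | 2-{(3R,5R)-3,5-dimethyl-5-[(2R,7E,11E)-2-methyl-12-phenyldodeca-7,11-dien-1-yl]-1,2-dioxolan-3-yl}ethan-1-ol | C[C@H](CCCC/C=C/CC/C=C/c1ccccc1)C[C@]1(C)C[C@@](C)(CCO)OO1 | intermediate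
28 | 2-{(3S,5R)-3,5-dimethyl-5-[(2R,7E,11E)-2-methyl-12-phenyldodeca-7,11-dien-1-yl]-1,2-dioxolan-3-yl}acetaldehyde | C[C@H](CCCC/C=C/CC/C=C/c1ccccc1)C[C@]1(C)C[C@@](C)(CC=O)OO1 | intermediate
29 | 2-{(3S,5R)-3,5-dimethyl-5-[(2R,7E,11E)-2-methyl-12-phenyldodeca-7,11-dien-1-yl]-1,2-dioxolan-3-yl}acetic acid | C[C@H](CCCC/C=C/CC/C=C/c1ccccc1)C[C@]1(C)C[C@@](C)(CC(=O)O)OO1 | target

Total step count: 16. Longest linear sequence: 14 (steps 1–4, 6–12, 14–16).

Steps most likely to fail

**Step 14.**
- **What may go wrong:** The peroxycarbenium ion may be intercepted by the styryl π bond of a second molecule. The tertiary cation may lose a proton before the ring closes. The O–O bond may cleave heterolytically with a 1,2-carbon shift (Hock/Criegee type). Facial selectivity may be lacking, so the ring isomers become hard to separate.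
- **Assignment of the isolated isomer:** The ring relationship would be assigned from NOE contacts across the ring (C3 methyl to the C6 methylene, C5 methyl to the C2 methylene). The C5/C7 relationship would be assigned from a crystalline derivative of the acid.
- **Fallback:** It sets out from 21 and comes back at 29. It splits the annulation into two polar bond formations and uses a far stronger π-nucleophile.
- **C4–C5 bond:** The silyl ketene acetal 1-methoxy-3-methyl-1-(trimethylsilyloxy)buta-1,3-diene F1 is made from methyl 3-methylbut-2-enoate with LDA and Me3SiCl. Its γ-carbon adds to the same ion (Me3SiOTf cat., CH2Cl2, −78 °C, vinylogous Mukaiyama-type addition). This should give methyl (2E,7R,12E,16E)-3,5,7-trimethyl-17-phenyl-5-(triethylsilylperoxy)heptadeca-2,12,16-trienoate F2.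
- **O–C3 bond:** Buffered fluoride (Bu4NF, AcOH) frees the tertiary hydroperoxide methyl (2E,7R,12E,16E)-5-hydroperoxy-3,5,7-trimethyl-17-phenylheptadeca-2,12,16-trienoate F3. A catalytic amine (Et2NH, CF3CH2OH) then closes the ring by reversible 5-exo-trig oxa-Michael addition.
- **Return to the route:** After separation of the isomers this gives methyl 2-{(3S,5R)-3,5-dimethyl-5-[(2R,7E,11E)-2-methyl-12-phenyldodeca-7,11-dien-1-yl]-1,2-dioxolan-3-yl}acetate F4. LiOH in aqueous THF then delivers 29, which makes steps 15 and 16 unnecessary.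

**Step 11.**
- **What may go wrong:** A second exchange at the ketal carbon may occur when peroxide is not limiting. Adventitious water may also hydrolyse the ketal back to the carbonyl stage.
- **Fallback:** It sets out from 19 and comes back at 20. It replaces the equilibrium exchange by an addition.
- **Sequence:** Methanol is eliminated from 19 with Me3SiOTf and iPr2NEt in CH2Cl2. This gives mainly the terminal enol ether (4R,9E,13E)-2-methoxy-4-methyl-14-phenyltetradeca-1,9,13-triene F5, and any internal regioisomer converges on the same product. Markovnikov addition of anhydrous ethereal H2O2 under PPTS catalysis at 0 °C then gives 20 in a medium free of methanol and water.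

**Step 9.**
- **What may go wrong:** The Grignard reagent may add directly (1,2) to the methyl ketone, and facial selectivity on the enone may be insufficient.
- **Fallback:** It sets out from 14 and comes back at 18. It moves the asymmetric addition to a less carbonyl-reactive acceptor.
- **Sequence:** The stabilised ylide S-ethyl 2-(triphenylphosphoranylidene)ethanethioate F6 is made from S-ethyl bromothioacetate and PPh3, then base. It converts 14 into S-ethyl (2E,8E,12E)-13-phenyltrideca-2,8,12-trienethioate F7. MeMgBr with CuBr·SMe2 and the same ferrocenyl diphosphine in tBuOMe at −75 °C should give S-ethyl (3R,8E,12E)-3-methyl-13-phenyltrideca-8,12-dienethioate F8. Me2CuLi in Et2O at −78 °C then turns the thioester into methyl ketone 18.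

Further compounds
F1 | step 14 | 1-methoxy-3-methyl-1-(trimethylsilyloxy)buta-1,3-diene (ketene acetal geometry not defined) | C=C(C)C=C(OC)O[Si](C)(C)C
F2 | step 14 | methyl (2E,7R,12E,16E)-3,5,7-trimethyl-17-phenyl-5-(triethylsilylperoxy)heptadeca-2,12,16-trienoate, both C5 epimers | C[C@H](CCCC/C=C/CC/C=C/c1ccccc1)CC(C)(C/C(C)=C/C(=O)OC)OO[Si](CC)(CC)CC
F3 | step 14 | methyl (2E,7R,12E,16E)-5-hydroperoxy-3,5,7-trimethyl-17-phenylheptadeca-2,12,16-trienoate, both C5 epimers | C[C@H](CCCC/C=C/CC/C=C/c1ccccc1)CC(C)(C/C(C)=C/C(=O)OC)OO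
F4 | step 14 | methyl 2-{(3S,5R)-3,5-dimethyl-5-[(2R,7E,11E)-2-methyl-12-phenyldodeca-7,11-dien-1-yl]-1,2-dioxolan-3-yl}acetate | C[C@H](CCCC/C=C/CC/C=C/c1ccccc1)C[C@]1(C)C[C@@](C)(CC(=O)OC)OO1
F5 | step 11 | (4R,9E,13E)-2-methoxy-4-methyl-14-phenyltetradeca-1,9,13-triene | C[C@H](CCCC/C=C/CC/C=C/c1ccccc1)CC(=C)OC
F6 | step 9 | S-ethyl 2-(triphenylphosphoranylidene)ethanethioate | CCSC(=O)C=P(c1ccccc1)(c1ccccc1)c1ccccc1
F7 | step 9 | S-ethyl (2E,8E,12E)-13-phenyltrideca-2,8,12-trienethioate | CCSC(=O)/C=C/CCCC/C=C/CC/C=C/c1ccccc1
F8 | step 9 | S-ethyl (3R,8E,12E)-3-methyl-13-phenyltrideca-8,12-dienethioate | C[C@H](CCCC/C=C/CC/C=C/c1ccccc1)CC(=O)SCC
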